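The plan rests on excising C8. In the seven-membered ring C1–C10–C9–C8–C7–C6–C5 this carbon carries the methyl group and is flanked by two oxygen-bearing carbons, C7 and C9. Taking it out leaves a rigid trans-fused hydrindan-7-one whose axial C1 methyl steers every facial choice. The key step returns C8. Chloro(methyl)carbene adds to the C7=C9 silyl enol ether and the cyclopropane opens. One operation thus delivers the seven-membered ring, the C7 ketone and the C8(methyl)=C9 alkene, which are the latent carbinol and epoxide. The precursor is a trans-hydrindane with C1, C4, C5 and C6 already in final configuration. Both hydroxyls are triethylsilyl ethers and the ketone is its kinetic trimethylsilyl enol ether.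

Key step: step 11

Numbering: daucane numbering is used for every bicyclic compound. C1 is the quaternary carbon with methyl, followed by C2, C3 and C4. C5 is the ring-fusion CH, followed by C6 and C7. C8 is the carbon inserted in step 11, followed by C9 and C10. β is the face of the C1 methyl and α is the opposite face.

Assumption: the two pseudoenantiomeric cinchona catalysts give opposite antipodes of 3. The one that furnishes (S)-3 is used, and its sense of induction is to be established at compound 4.

Step 1
Reactants: 1 3-methylcyclopentane-1,2-dione (enol form); 2 methyl vinyl ketone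
Product: 3 (S)-3-methyl-3-(3-oxobutyl)cyclopentane-1,2-dione
Conditions: cinchona-derived tertiary amine–squaramide catalyst (10 mol %), CH2Cl2, −20 °C, 2 (0.9 equiv) added slowly
Reagents that add atoms: none
Why: Proposed new method: the quinuclidine nitrogen deprotonates the acidic enol O–H of 1 to an ion-paired enolate whose only carbon terminus is the methyl-bearing ring carbon, the squaramide N–H groups bind the carbonyl of 2, and C–C bond formation inside this assembly distinguishes the two faces of the planar enolate and sets the quaternary C1 as (S); the closest known reaction types are the cinchona-catalysed enantioselective Michael additions of α-substituted cyclic β-dicarbonyl compounds to vinyl ketones and of unsubstituted cyclopentane-1,2-dione to nitroalkenes, whereas a 3-alkyl-1,2-dione has not been shown to give a quaternary centre in this way.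

Step 2
Reactants: 3 (S)-3-methyl-3-(3-oxobutyl)cyclopentane-1,2-dione
Product: 4 (S)-7a-methyl-2,6,7,7a-tetrahydro-1H-indene-3,5-dione (C4=O, C5=C6, C7=O)
Conditions: p-TsOH·H2O (10 mol %), toluene, reflux, Dean–Stark
Reagents that add atoms: none
Why: Acid-catalysed intramolecular aldol condensation (closing half of a Robinson annulation), in which only attack of the terminal methyl carbon (C6) on the carbonyl beside the quaternary centre (C5) closes a six-membered ring that can dehydrate into conjugation, while the acidic medium avoids the retro-Michael path by which base could erode C1.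

Step 3
Reactants: 4 bicyclic ene-dione
Product: 5 C7 ethylene ketal of 4 (C4=O still conjugated with C5=C6)
Conditions: (TMSOCH2)2 (1.05 equiv), TMSOTf (5 mol %), CH2Cl2, −78 °C; pyridine quench
Reagents that add atoms: 1,2-bis(trimethylsilyloxy)ethane, C[Si](C)(C)OCCO[Si](C)(C)C
Why: Noyori ketalisation under aprotic conditions, in which the cyclohexenone carbonyl C7 rehybridises to sp3 more readily than the cyclopentenone-type carbonyl C4, the alkene stays put because it remains conjugated with C4=O, and a dioxolane resists loss of alcohol to a dienol ether and later β-elimination better than an acyclic ketal.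

Step 4
Reactants: 5 ketal enone
Product: 6 4β-allylic alcohol (C5=C6, C7 dioxolane)
Conditions: NaBH4, CeCl3·7H2O, MeOH, −78 to −40 °C
Reagents that add atoms: none
Why: Luche 1,2-reduction, in which hydride reaches the C4 carbonyl from the α face away from the C1 methyl and gives the 4β alcohol, a centre that is erased in step 6 but meanwhile keeps the α face of the alkene open.

Step 5
Reactants: 6 4β-allylic alcohol
Product: 8 trans-fused 4β,6α-diol C7 dioxolane (C5–H α), via C6 organoborane 7 (not isolated)
Conditions: BH3·THF (3 equiv), THF, 0 °C to rt; then 3 M NaOH, 30% H2O2, 0 °C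
Reagents that add atoms: hydrogen peroxide, OO
Why: Hydroboration–oxidation, in which borane adds syn to the trisubstituted alkene from the α face (opposite the axial C1 methyl and the 4β oxygen) with boron on the less substituted C6, so that C5–H (α, trans fusion) and C6–OH (α, equatorial, retention in the oxidation) are fixed together, and the equatorial C–B bond has no antiperiplanar ketal C–O bond for β-elimination.

Step 6
Reactants: 8 4β,6α-diol ketal
Product: 9 trans-fused 6α-hydroxy-4-ketone C7 dioxolane
Conditions: TEMPO (20 mol %), PhI(OAc)2 (1.1 equiv), CH2Cl2, 0 °C to rt; crude 9 used at once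
Reagents that add atoms: none
Why: Oxoammonium (TEMPO) oxidation, which is governed by steric access: C4–OH has a methylene neighbour and an exposed α hydrogen, whereas C6–OH is wedged between the ketal carbon and the ring fusion and its hydrogen is syn-axial to the C1 methyl, and the nearly neutral medium should spare the epimerisable C5 and the β-hydroxy ketone.

Step 7
Reactants: 9 6α-hydroxy-4-ketone; 10 isopropylmagnesium chloride
Product: 11 4α-isopropyl-4β,6α-diol C7 dioxolane
Conditions: CeCl3 (dried, 4 equiv) and 10 (3.5 equiv), THF, −78 °C, then 9; sat. NH4Cl at −78 °C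
Reagents that add atoms: none
Why: Organocerium 1,2-addition, whose low basicity suppresses enolisation, C5 epimerisation and β-hydride reduction; the first equivalent turns C6–OH into an alkoxide that cannot be eliminated and holds cerium on the α face, and isopropyl then adds to C4=O from that face, opposite the C1 methyl, giving 4β-OH and 4α-isopropyl.

Step 8
Reactants: 11 tertiary carbinol ketal
Product: 12 4β,6α-dihydroxy-4α-isopropyl trans-hydrindan-7-one
Conditions: 2 M HCl, THF, rt
Reagents that add atoms: water, O
Why: Acid hydrolysis of the dioxolane, which is safe because the tertiary C4–OH is γ to the new carbonyl (no elimination path) and dilute aqueous acid at room temperature should neither ionise it nor shift the α-ketol.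

Step 9
Reactants: 12 dihydroxy ketone
Product: 13 4β,6α-bis(triethylsilyloxy) ketone
Conditions: TESOTf (3 equiv), 2,6-lutidine (5 equiv), CH2Cl2, −78 to 0 °C
Reagents that add atoms: triethylsilyl trifluoromethanesulfonate, CC[Si](CC)(CC)OS(=O)(=O)C(F)(F)F
Why: Silyl triflate silylation is strong enough for the tertiary C4–OH as well as the secondary C6–OH, so both are capped against the bases of steps 10–12 and the α-ketol can no longer isomerise.

Step 10
Reactants: 13 bis(triethylsilyloxy) ketone
Product: 15 C7=C9 trimethylsilyl enol ether, via lithium enolate 14 (not isolated)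
Conditions: LDA (1.3 equiv), TMSCl (3 equiv, present from the start), THF, −78 °C; Et3N, pentane, cold aq. NaHCO3; used crude
Reagents that add atoms: chlorotrimethylsilane, C[Si](C)(C)Cl
Why: Kinetic deprotonation with in situ trapping, in which LDA takes a proton from the open C9 methylene and not from the C6 methine, which is screened by its silyloxy group, the ring fusion and the syn-axial C1 methyl, and TMSCl captures the enolate on oxygen before it can equilibrate.

Step 11
Reactants: 15 C7=C9 trimethylsilyl enol ether; 16 1,1-dichloroethane
Product: 18 trans-fused bicyclo[5.3.0] enone (C7=O, C8(methyl)=C9, 4β,6α-bis-OTES), via chlorocyclopropane 17 (not isolated)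
Conditions: 16 (6 equiv), n-BuLi (4 equiv, slow addition), Et2O, −40 °C to rt; solvent exchanged for toluene, Et3N (1 equiv), 110 °C
Reagents that add atoms: none
Why: n-BuLi deprotonates 16 and loss of LiCl releases chloro(methyl)carbene, which adds in a concerted manner to the electron-rich C7=C9 bond and forms the C7–C8 and C8–C9 bonds of 17; on heating, the chloride lying over the six-membered ring departs while the old C7–C9 bond breaks in a disrotatory sense, pushed by the siloxy oxygen, and the 2-siloxyallyl cation gives up its silyl group to chloride to end as the C7 ketone conjugated with C8(methyl)=C9. The closest known reaction type is halocarbene cyclopropanation of cyclohexanone silyl enol ethers followed by cyclopropyl-to-allyl opening to 2-substituted cyclohept-2-enones. The three-membered ring closes by [2+1] cycloaddition, and the seven-membered ring arises not by cyclisation but by electrocyclic cleavage of the shared bond of the bicyclo[4.1.0]heptane unit. No stereocentre is created in 18, because the three cyclopropane centres vanish again (the face of carbene attack is therefore immaterial) and C1, C4, C5 and C6 are untouched. The selectivity needed is regiochemical and was secured in step 10, and chemoselectivity follows because the enol ether is the only π bond and both hydroxyls are silylated. The epimer with methyl pointing away from the ring and chlorine over it, expected to predominate, is the one whose opening is symmetry-allowed.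

Step 12
Reactants: 18 bicyclo[5.3.0] enone
Product: 19 8α,9α-epoxy-7-ketone (4β,6α-bis-OTES)
Conditions: TBHP (decane, 3 equiv), DBU (1.5 equiv), CH2Cl2, 0 °C to rt
Reagents that add atoms: tert-butyl hydroperoxide, CC(C)(C)OO
Why: Weitz–Scheffer nucleophilic epoxidation, in which the peroxide anion adds to C9 from the α face, away from the C1 methyl, and the enolate closes onto oxygen on the same face, so that C8 and C9 are set together (epoxide α, C8 methyl β).

Step 13
Reactants: 19 bis-silylated epoxy ketone
Product: 20 8α,9α-epoxy-4β,6α-dihydroxy-7-ketone
Conditions: Et3N·3HF (10 equiv), MeCN, rt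
Reagents that add atoms: none
Why: Fluoride-driven desilylation in a nearly neutral medium removes both triethylsilyl ethers without base-induced α-ketol shift, at a stage where the adjacent carbonyl deactivates the epoxide towards acid opening.

Step 14
Reactants: 20 epoxy dihydroxy ketone
Product: 21 8α,9α-epoxy-4β,6α,7β-triol
Conditions: Me4NBH(OAc)3 (5 equiv), MeCN–AcOH (4:1), −30 °C; aq. Rochelle salt/NaHCO3
Reagents that add atoms: none
Why: Hydroxyl-directed triacetoxyborohydride reduction (Evans–Saksena type), in which the reagent is too weak to reduce the ketone until boron has bound to the α-oriented C6–OH, hydride is then passed to the α face of C7=O, also the face away from the C8 methyl, and 7β-OH results trans to C6–OH.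

Step 15
Reactants: 21 epoxy triol; 22 4-(benzyloxy)benzoic acid
Product: 23 6α-[4-(benzyloxy)benzoate] of 21
Conditions: 22 (1.05 equiv), DCC (1.1 equiv), DMAP (0.2 equiv), CH2Cl2, 0 °C
Reagents that add atoms: none
Why: Steglich esterification with one equivalent of acid should take C6–OH, because C7–OH is neopentyl-like beside the fully substituted C8 and cis to its methyl, C4–OH is tertiary, and the non-alkoxide conditions avoid epoxide migration.

Step 16
Reactants: 23 benzyl-protected ester
Product: 24 8α,9α-epoxy-4β,7β-dihydroxydaucan-6α-yl 4-hydroxybenzoate (CNP0290052.1)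
Conditions: H2 (1 atm), 10% Pd/C, EtOAc, rt
Reagents that add atoms: none
Why: Hydrogenolysis of the benzyl aryl ether in a neutral solvent frees the phenol and leaves the aliphatic epoxide, the ester and the alcohols untouched.

Compound list
1 | 3-methylcyclopentane-1,2-dione, enol form (2-hydroxy-3-methylcyclopent-2-enone) | CC1=C(O)C(=O)CC1 | starting material
2 | methyl vinyl ketone | CC(=O)C=C | starting material
3 | (S)-3-methyl-3-(3-oxobutyl)cyclopentane-1,2-dione (drawn as diketone; enolises towards the ring CH2) | O=C1CC[C@](C)(CCC(C)=O)C1=O | intermediate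
4 | (S)-7a-methyl-2,6,7,7a-tetrahydro-1H-indene-3,5-dione (C4=O, C5=C6, C7=O, C1 methyl β) | O=C1CC[C@]2(C)CCC(=O)C=C12 | intermediate
5 | C7 spiro-1,3-dioxolane of 4, C4=O conjugated with C5=C6 | O=C1CC[C@]2(C)CCC3(OCCO3)C=C12 | intermediate
6 | allylic alcohol, C4–OH β (4S), C5=C6, C7 dioxolane | O[C@H]1CC[C@]2(C)CCC3(OCCO3)C=C12 | intermediate
7 | organoborane, C6–BH2 α, C5–H α, C4–OBH2 β, C7 dioxolane | BO[C@H]1CC[C@]2(C)CCC3(OCCO3)[C@H](B)[C@H]21 | intermediate
8 | trans-fused diol, C4–OH β, C5–H α, C6–OH α, C7 dioxolane | O[C@H]1CC[C@]2(C)CCC3(OCCO3)[C@H](O)[C@H]21 | intermediate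
9 | trans-fused C4 ketone, C5–H α, C6–OH α, C7 dioxolane | O=C1CC[C@]2(C)CCC3(OCCO3)[C@H](O)[C@H]21 | intermediate
10 | isopropylmagnesium chloride | CC(C)[Mg]Cl | starting material
11 | tertiary carbinol, C4–OH β and isopropyl α, C6–OH α, C7 dioxolane | CC(C)[C@]1(O)CC[C@]2(C)CCC3(OCCO3)[C@H](O)[C@H]21 | intermediate
12 | 4β,6α-dihydroxy-4α-isopropyl trans-hydrindan-7-one | CC(C)[C@]1(O)CC[C@]2(C)CCC(=O)[C@H](O)[C@H]21 | intermediate
13 | 4β,6α-bis(triethylsilyloxy)-4α-isopropyl trans-hydrindan-7-one | CC(C)[C@]1(O[Si](CC)(CC)CC)CC[C@]2(C)CCC(=O)[C@H](O[Si](CC)(CC)CC)[C@H]21 | intermediate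
14 | lithium enolate of 13, C7(O–)=C9 | [Li+].CC(C)[C@]1(O[Si](CC)(CC)CC)CC[C@]2(C)CC=C([O-])[C@H](O[Si](CC)(CC)CC)[C@H]21 | intermediate
15 | C7=C9 trimethylsilyl enol ether, 4β,6α-bis-OTES | CC(C)[C@]1(O[Si](CC)(CC)CC)CC[C@]2(C)CC=C(O[Si](C)(C)C)[C@H](O[Si](CC)(CC)CC)[C@H]21 | intermediate
16 | 1,1-dichloroethane | CC(Cl)Cl | starting material
17 | chlorocyclopropane C7(OTMS)–C8(Cl)(CH3)–C9 fused to the six-membered ring (mixture at C7, C8, C9) | CC(C)[C@]1(O[Si](CC)(CC)CC)CC[C@]2(C)CC3C(C)(Cl)C3(O[Si](C)(C)C)[C@H](O[Si](CC)(CC)CC)[C@H]21 | intermediate
18 | trans-fused bicyclo[5.3.0] enone, C7=O, C8(methyl)=C9, 4β,6α-bis-OTES | CC(C)[C@]1(O[Si](CC)(CC)CC)CC[C@]2(C)CC=C(C)C(=O)[C@H](O[Si](CC)(CC)CC)[C@H]21 | intermediate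
19 | 8α,9α-epoxy-7-ketone, 4β,6α-bis-OTES | CC(C)[C@]1(O[Si](CC)(CC)CC)CC[C@]2(C)C[C@@H]3O[C@]3(C)C(=O)[C@H](O[Si](CC)(CC)CC)[C@H]21 | intermediate
20 | 8α,9α-epoxy-4β,6α-dihydroxy-7-ketone | CC(C)[C@]1(O)CC[C@]2(C)C[C@@H]3O[C@]3(C)C(=O)[C@H](O)[C@H]21 | intermediate
21 | 8α,9α-epoxy-4β,6α,7β-triol | CC(C)[C@]1(O)CC[C@]2(C)C[C@@H]3O[C@]3(C)[C@@H](O)[C@H](O)[C@H]21 | intermediate
22 | 4-(benzyloxy)benzoic acid | OC(=O)c1ccc(OCc2ccccc2)cc1 | starting material
23 | 8α,9α-epoxy-4β,7β-dihydroxydaucan-6α-yl 4-(benzyloxy)benzoate | CC(C)[C@]1(O)CC[C@]2(C)C[C@@H]3O[C@]3(C)[C@@H](O)[C@H](OC(=O)c3ccc(OCc4ccccc4)cc3)[C@H]21 | intermediate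
24 | 8α,9α-epoxy-4β,7β-dihydroxydaucan-6α-yl 4-hydroxybenzoate (CNP0290052.1) | CC(C)[C@]1(O)CC[C@]2(C)C[C@@H]3O[C@]3(C)[C@@H](O)[C@H](OC(=O)c3ccc(O)cc3)[C@H]21 | target

Total step count: 16. Longest linear sequence: 16 steps (from 1 and 2).

Steps most likely to fail

Step 1. Three processes could spoil it:
- weak face discrimination in the ion pair;
- a second Michael addition by the product, which is again enolisable;
- reversible O-alkylation that ties up material.

The fallback sets out from 1 and 2 and comes back at 6. It replaces asymmetric catalysis by a racemic series with enzymatic resolution. An achiral amine base (Et3N, CH2Cl2) would give the racemic triketone F1. The conditions of steps 2, 3 and 4 then lead through the racemic ene-dione F2 and the racemic ketal enone F3 to the racemic cis allylic alcohol F4. Lipase-catalysed transesterification (Burkholderia cepacia lipase, vinyl acetate, MTBE, rt) is a standard kinetic resolution of cyclic secondary allylic alcohols. By the usual size model it should acylate the (4R) antipode to the antipodal acetate F5 and leave 6. Compound 6 is separated by chromatography and taken into step 5.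

Step 6. Three processes could spoil it:
- insufficient discrimination between the two secondary hydroxyls;
- epimerisation at C5 towards the cis-fused ketone;
- loss of water from the β-hydroxy ketone during oxidation or handling.

The fallback sets out from 5 and comes back at 11. It reverses the order of events, so that no hydroxy ketone and no selective oxidation are needed. The isopropylcerium reagent from 10 (THF, −78 °C) adds 1,2 to the C4 enone carbonyl of 5 from the α face. At this point there is no α stereocentre to lose, and the product is the tertiary allylic alcohol F6. Hydroboration with BH3·THF places boron on C6, remote from the isopropyl group, from the face opposite the C1 methyl and gives the tertiary-carbinol organoborane F7. Alkaline peroxide then gives 11.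

Step 15. Poor site selectivity between the C6 and C7 hydroxyls, or acyl migration between them, could spoil it. The fallback sets out from 20 and comes back at 23. It acylates before the second secondary hydroxyl exists. Steglich esterification of 20 with 22 finds C6–OH as the only acylable hydroxyl and gives the epoxy keto ester F8. The C7 ketone is then reduced under reagent control by a Corey–Bakshi–Shibata reduction. The oxazaborolidine antipode is matched to α-face delivery, with catecholborane in toluene at −40 °C. These conditions are non-basic and generate no free alkoxide, so ester and epoxide migration are avoided. The product is 23.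

Further compounds
F1 | step 1 | racemic 3-methyl-3-(3-oxobutyl)cyclopentane-1,2-dione | O=C1CC[C@](C)(CCC(C)=O)C1=O.O=C1CC[C@@](C)(CCC(C)=O)C1=O
F2 | step 1 | racemic 7a-methyl-2,6,7,7a-tetrahydro-1H-indene-3,5-dione | O=C1CC[C@]2(C)CCC(=O)C=C12.O=C1CC[C@@]2(C)CCC(=O)C=C12
F3 | step 1 | racemic C7 ethylene ketal of the ene-dione | O=C1CC[C@]2(C)CCC3(OCCO3)C=C12.O=C1CC[C@@]2(C)CCC3(OCCO3)C=C12
F4 | step 1 | racemic allylic alcohol, C4–OH cis to the C1 methyl | O[C@H]1CC[C@]2(C)CCC3(OCCO3)C=C12.O[C@@H]1CC[C@@]2(C)CCC3(OCCO3)C=C12
F5 | step 1 | acetate of the (4R) antipode of 6 | CC(=O)O[C@@H]1CC[C@@]2(C)CCC3(OCCO3)C=C12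
F6 | step 6 | tertiary allylic alcohol, C4–OH β and isopropyl α, C5=C6, C7 dioxolane | CC(C)[C@]1(O)CC[C@]2(C)CCC3(OCCO3)C=C12
F7 | step 6 | organoborane from F6, C6–BH2 α, C5–H α, C4–OBH2 β | CC(C)[C@]1(OB)CC[C@]2(C)CCC3(OCCO3)[C@H](B)[C@H]21
F8 | step 15 | 8α,9α-epoxy-4β-hydroxy-7-oxodaucan-6α-yl 4-(benzyloxy)benzoate | CC(C)[C@]1(O)CC[C@]2(C)C[C@@H]3O[C@]3(C)C(=O)[C@H](OC(=O)c3ccc(OCc4ccccc4)cc3)[C@H]21
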